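Follow one molecule of starting material through the larch run and ask its chance of ending as target. Feed and reaction overlap there and the percentages count the whole charge, so what has reacted at any time is the part fed so far, time over dosing time, less the starting material read.

| flask | starting material | protic impurity | remark | time |
|---|---|---|---|---|
| larch | 0.75 M (fed, over 20 s) | 0.75 M | run made earlier; the fed solution adds 0.10 times the starting volume |  |
| flask | 1.5 M (fed, over 20 s) | 0.750 M | the fed solution adds 0.10 times the starting volume | 10 min |

larch run (percent of the starting material charged)

| time / s | target / % | starting material / % |
|---|---|---|
| 10.0 | 12 | 28 |
| 12.0 | 16 | 33 |
| 25.0 | 38 | 19 |
| 60.0 | 42 | 0 |

(scatter of a reading: 2 percentage points)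

- charges are per starting volume, the dose included; the dosed solution carries all of it
- percentages count the whole charge, also what has not yet gone in

- the best time, 10 min at the latest, for target
- the amount of target, in percent of the starting material charged, at that time

Read the larch table downward, dividing target by what has reacted. The first row gives 0.545 and the second 0.593. The next row gives 0.469. The last row, with starting material at 0 %, gives 0.420, and this is the overall target share (the selectivity), target formed per molecule reacted.

Now set the last two rows against each other. While the 19 % of starting material read at 25.0 s went, target rose by 4 percentage points, a share of 0.211, so within the scatter of 2 points per reading late molecules read worse than early ones.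

The flask holds twice the larch charge of starting material and half the protic impurity per starting material. A loss taking two molecules of starting material grows with c(starting material), and we take that as the stronger effect. So we commit, for the flask, to a share below 0.420, which puts target under 42 %, with the peak by about 60.0 s.

The forecast gives 42 % at 1.5 min, holding of the two effects of doubling that “These roughly cancel”, so our reckoning is lower and earlier.

The flask gives 36.7 % at 0.698 min, with starting material at 2.82 % by then.

    starting material ⇌ target (K = 29.4, k = 0.0688 /s)
    target ⇌ isomer of the product A (K = 0.824, k = 0.0199 /s)
    isomer of the product A ⇌ starting material (k = 0.00166 /s)
    2 starting material → self-condensation product (k = 0.0392 /M/s)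
    starting material + protic impurity → quenched substrate (k = 0.0169 /M/s)
    target ⇌ isomer of the product B (K = 0.200, k = 0.0169 /s)

The target share of the flask at its best time is 0.378, lower than the 0.420 read in the larch run at 60.0 s. At 10.0 min the share in the flask is 0.337. A neighbour flask charged with 3.0 M of protic impurity has a share of 0.230 at that time, with quenched substrate at 40.0 %.

The readings are calculated with constants of no real substance; noise was put on by code.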